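**Assumption:** the target SMILES has no stereocentre and no stereogenic double bond (the prenyl terminus is gem-dimethyl). The molecule is therefore achiral and the "single enantiomer" requirement does not apply. The L-alanine stereocentre carried through the route is deliberately destroyed when the ring aromatises in Step 6.

## Retrosynthetic overview
1. Avoided: the cyclo(Ala–7-prenyl-Trp) diketopiperazine with late N-oxidation and O-methylation. Here the N–O and OMe groups are built into an acyclic chain, so no oxidant ever meets the indole or the prenyl group.
2. Last disconnection, N1–C2: the pyrazinone closes by acylation of an E-oxime nitrogen by the alanine ester, followed by an aromatising C3–H to O tautomerisation. An oximino acid plus an amino acid is exactly the oxidation level of the target.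
3. Indole C3–CH2 disconnection: 7-prenylindole adds to a 2-nitrosoalkene. Fluoride releases this species from an α-bromo O-TBS oxime that already carries the O-methyl imidate (future C5–OMe) and the Ala ester.
4. The fragment comes from bromopyruvic acid and L-Ala-OMe, then TBSONH2, then MeOTf. 7-Prenylindole comes from 7-bromoindole and prenylBpin by an α-selective Suzuki coupling.
5. Ring order: the indole is bought intact, and the N-hydroxypyrazinone ring is formed in the final step.

## Route

**Step 1**
Reactants: 1, 7-bromo-1H-indole; 2, 3-methylbut-2-enylboronic acid pinacol ester (prenylBpin)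
Product: 3, 7-(3-methylbut-2-en-1-yl)-1H-indole (7-prenylindole)
Conditions: Pd-PEPPSI-IPent (2 mol %), 5 M aq KOH, THF, 70 °C
Reagents that add atoms: prenylBpin (2), CC(C)=CCB1OC(C)(C)C(C)(C)O1
Why: This is an α-selective allyl–aryl Suzuki–Miyaura coupling in which the very bulky NHC ligand forces reductive elimination from the unhindered CH2 terminus to give the linear prenyl isomer, the free indole N–H tolerates aqueous KOH, and no stereocentre is formed.

**Step 2**
Reactants: 4, 3-bromopyruvic acid; 5, L-alanine methyl ester hydrochloride
Product: 6, methyl (2S)-2-[(3-bromo-2-oxopropanoyl)amino]propanoate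
Conditions: (i) 4, Cl2CHOMe (1.1 equiv), neat, 45 °C, strip volatiles; (ii) 5, 2,6-lutidine (2.1 equiv), CH2Cl2, −40 → 0 °C
Reagents that add atoms: none beyond reactants 4 and 5 (Cl2CHOMe only activates the acid)
Why: This is an amidation through the α-keto acid chloride, where N-acylation at low temperature is far faster than N-alkylation by the bromoketone, the hindered base cannot quaternise, and the (S)-centre is simply carried along until it is erased in Step 6.

**Step 3**
Reactants: 6; 7, O-(tert-butyldimethylsilyl)hydroxylamine
Product: 8, methyl (2S)-2-{[3-bromo-2-(tert-butyldimethylsilyloxyimino)propanoyl]amino}propanoate (E/Z mixture)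
Conditions: 7 (1.1 equiv), PPTS (10 mol %), 4 Å MS, CH2Cl2, rt
Reagents that add atoms: TBSONH2 (7), NO[Si](C)(C)C(C)(C)C
Why: This is an oxime-ether condensation in which the doubly activated ketone reacts faster than SN2 at CH2Br (as with bromopyruvate esters), the silyl cap blocks premature HBr loss, and the C=N geometry is irrelevant because Step 5 erases it.

**Step 4**
Reactants: 8
Product: 9, methyl (2S)-2-{[3-bromo-1-methoxy-2-(tert-butyldimethylsilyloxyimino)propylidene]amino}propanoate (the O-methyl imidate)
Conditions: MeOTf (1.1 equiv), CH2Cl2, 0 °C → rt; then cold sat. aq NaHCO3; used at once without chromatography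
Reagents that add atoms: methyl triflate, COS(=O)(=O)C(F)(F)F
Why: This is kinetic O-methylation of a secondary amide (imidate or lactim-ether formation), where the amide oxygen is the only good nucleophile because the oxime is silyl-shielded, and the product remains as the N-protonated imidatonium triflate, which prevents over-methylation, until bicarbonate releases it.

**Step 5**
Reactants: 3 (1.0 equiv); 9 (1.3 equiv)
Product: 10, methyl 2-{[(2E)-2-(hydroxyimino)-1-methoxy-3-[7-(3-methylbut-2-enyl)-1H-indol-3-yl]propylidene]amino}propanoate (used crude)
Conditions: TBAF (1.0 M in THF, 1.05 equiv relative to 9, syringe pump over 2 h), 4 Å MS, CH2Cl2, −20 °C → rt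
Reagents that add atoms: none (fluoride removes TBS and bromide leaves)
Why: Fluoride-triggered 1,4-elimination of an α-halo O-silyl oxime gives a transient 2-nitrosoalkene, which the indole C2=C3 bond traps by inverse-demand hetero-Diels–Alder addition and oxazine ring-opening (a formal C3 Michael addition), so O and CH2 are cis and the oxime emerges E with its N lone pair facing the imidate arm; only the imidoyl substituent is new, and indole far exceeds the prenyl alkene in nucleophilicity.

**Step 6**
Reactants: 10
Product: 11, astepyrazinoxide, 1-hydroxy-5-methoxy-3-methyl-6-{[7-(3-methylbut-2-en-1-yl)-1H-indol-3-yl]methyl}pyrazin-2(1H)-one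
Conditions: NaOMe (1.5 equiv), dry MeOH, 0 → 45 °C; then aq citric acid to pH 4 and an EDTA wash
Reagents that add atoms: none (MeOH is lost)
Why: Proposed new method: in the E-oximate the oxygen is held trans to the chain and the E-imidate places the Ala ester cis to C6, so only 6-exo attack of the oxime nitrogen on the ester is possible, giving an N-acyl nitrone whose doubly activated C3–H is removed irreversibly to form the aromatic hydroxamate (this destroys the Ala stereocentre), while every methoxide exchange at the ester or imidate is degenerate and any O-acyl by-product is re-opened by methoxide; the closest known reactions are oxime-N ring closure onto nitriles giving 2-aminopyrazine 1-oxides and the 2-pyrone plus hydroxylamine synthesis of 1-hydroxy-2-pyridones.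

## Compound list
1 | 7-bromo-1H-indole | Brc1cccc2cc[nH]c12 | starting material
2 | prenylboronic acid pinacol ester | CC(C)=CCB1OC(C)(C)C(C)(C)O1 | starting material
3 | 7-prenyl-1H-indole | CC(C)=CCc1cccc2cc[nH]c12 | intermediate
4 | 3-bromopyruvic acid | OC(=O)C(=O)CBr | starting material
5 | L-alanine methyl ester hydrochloride | COC(=O)[C@H](C)N.Cl | starting material
6 | N-(bromopyruvoyl)-L-alanine methyl ester | COC(=O)[C@H](C)NC(=O)C(=O)CBr | intermediate
7 | O-(tert-butyldimethylsilyl)hydroxylamine | NO[Si](C)(C)C(C)(C)C | starting material
8 | O-TBS bromo-oxime amide (E/Z mixture, inconsequential) | COC(=O)[C@H](C)NC(=O)C(CBr)=NO[Si](C)(C)C(C)(C)C | intermediate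
9 | O-TBS bromo-oxime O-methyl imidate | COC(=O)[C@H](C)N=C(OC)C(CBr)=NO[Si](C)(C)C(C)(C)C | intermediate
10 | (E)-α-oximino O-methyl imidate of the 7-prenylindolyl chain (imidate C=N inverts freely; Ala centre inconsequential) | COC(=O)[C@H](C)N=C(OC)/C(Cc1c[nH]c2c(CC=C(C)C)cccc12)=N/O | intermediate
11 | astepyrazinoxide (achiral) | COc1nc(C)c(=O)n(O)c1Cc1c[nH]c2c(CC=C(C)C)cccc12 | target

## Summary
**Total steps:** 6. Steps 5 and 6 can be telescoped by adding NaOMe/MeOH to crude 10, which gives 5 operations.
**Longest linear sequence:** 5 (Steps 2 → 3 → 4 → 5 → 6). Step 1 is a one-step side branch.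

**Three steps most likely to fail, with fallbacks**
1. **Step 6:** the oxime nitrogen may not acylate with a simple methyl ester.
   Fallback: change the ring-closing electrophile to a nitrile.
   - Build the fragment from 2-aminopropanenitrile instead of Ala-OMe.
   - Ring closure then becomes the precedented oxime-N to nitrile cyclisation, giving the 2-amino-5-methoxypyrazine 1-oxide.
   - Convert C2–NH2 to the hydroxamic acid by hot alkaline hydrolysis.
2. **Step 5:** the imidoyl-substituted nitrosoalkene may oligomerise or react sluggishly.
   Fallback: move the C–C bond formation to the start of a linear sequence.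
   - Alkylate 3 with the well-precedented ethyl 2-nitrosoacrylate, generated from commercial ethyl 3-bromo-2-(hydroxyimino)propanoate and Na2CO3.
   - Saponify, then couple with Ala-OMe using EDC.
   - O-silylate the oxime, methylate with MeOTf, and desilylate to rejoin the route at 10.
3. **Step 4:** imidate 9 may self-alkylate or hydrolyse, or the amide may be too unreactive.
   Fallback: postpone the O-methylation until after ring closure.
   - Couple amide 8 with 3 under fluoride.
   - Saponify and close the ring at the amide level by carboxyl activation, giving the 1-hydroxy dehydro-diketopiperazine (or its 1,5-dihydroxypyrazinone tautomer).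
   - Cap the more acidic N–OH as its TBS ether.
   - O-methylate the remaining lactam with Me3OBF4 and isomerise with base to the aromatic tautomer.
   - Desilylate to give 11.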